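The biflavone is cut inside ring A of unit 2 (the 7-methoxyflavone joined through C8) instead of at the crowded biaryl bond to C6 of unit 1 (the 4'-methoxyflavone). In that ring the aryl-bearing C8 lies between C7–OMe and C8a–O1, the 2-aryl-3-alkoxyphenol pattern that a vinylketene–ynol ether benzannulation gives. Heating a 6-(methoxyethynyl)flavone (unit 1 with O7 benzyl and O5 methyl) with 3-ethoxycyclobutenone should grow this ring on the alkyne in one operation, forming C8–C8a and C6–C7 and leaving the three ring oxygens differentiated as OH, OMe and OEt. Ring C of unit 2 is then built by acylation, chalcone formation and oxidative cyclisation, and BCl3 unmasks the four hydroxyls.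

Key step: step 8

Remark: the tetra-ortho-substituted biaryl axis between C6 of unit 1 and C8 of unit 2 is a stereogenic element that the target structure leaves unassigned; it is made as the racemate from compound 18 onward and no step has to control it.

Step 1
Reactants: 1 2',4',6'-trihydroxyacetophenone
Product: 2 1-[2,4-bis(benzyloxy)-6-hydroxyphenyl]ethan-1-one
Conditions: BnBr (2.1 equiv), K2CO3, DMF, rt
Reagents that add atoms: benzyl bromide, BrCc1ccccc1
Why: Williamson etherification takes the two unchelated hydroxyls, while the third, hydrogen-bonded to the acetyl carbonyl, is far less nucleophilic and stays free for the later ring closure.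

Step 2
Reactants: 2 1-[2,4-bis(benzyloxy)-6-hydroxyphenyl]ethan-1-one, 3 4-methoxybenzaldehyde
Product: 4 (E)-1-[2,4-bis(benzyloxy)-6-hydroxyphenyl]-3-(4-methoxyphenyl)prop-2-en-1-one
Conditions: KOH (50% aq.), EtOH, rt
Reagents that add atoms: none
Why: Claisen–Schmidt condensation of the methyl ketone enolate with the non-enolisable aldehyde, followed by dehydration, should give the (E)-chalcone.

Step 3
Reactants: 4 (E)-1-[2,4-bis(benzyloxy)-6-hydroxyphenyl]-3-(4-methoxyphenyl)prop-2-en-1-one
Product: 5 5,7-bis(benzyloxy)-2-(4-methoxyphenyl)chromen-4-one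
Conditions: I2 (10 mol %), DMSO, 130 °C
Reagents that add atoms: none
Why: Iodine-catalysed oxidative cyclisation of a 2'-hydroxychalcone, with DMSO as terminal oxidant, closes the pyranone ring and dehydrogenates it to the flavone.

Step 4
Reactants: 5 5,7-bis(benzyloxy)-2-(4-methoxyphenyl)chromen-4-one
Product: 6 7-(benzyloxy)-5-hydroxy-2-(4-methoxyphenyl)chromen-4-one (7-O-benzylacacetin)
Conditions: BCl3 (1.1 equiv), CH2Cl2, −78 °C; then H2O
Reagents that add atoms: none
Why: Chelation-controlled Lewis acid ether cleavage, in which BCl3 held between the C4 carbonyl and O5 removes only the peri benzyl group at low temperature and leaves the O7 benzyl and 4'-methyl ethers.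

Step 5
Reactants: 6 7-(benzyloxy)-5-hydroxy-2-(4-methoxyphenyl)chromen-4-one
Product: 7 7-(benzyloxy)-5-hydroxy-6-iodo-2-(4-methoxyphenyl)chromen-4-one
Conditions: BnMe3N·ICl2 (1.1 equiv), CaCO3, CH2Cl2–MeOH, rt
Reagents that add atoms: benzyltrimethylammonium dichloroiodate, C[N+](C)(C)Cc1ccccc1.Cl[I-]Cl
Why: Electrophilic aromatic iodination directed by the free 5-hydroxyl goes to its ortho carbon C6, the established site for 5-hydroxy-7-alkoxyflavones, whereas fully etherified 5,7-dialkoxyflavones react at C8, which is why O5 was unmasked first.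

Step 6
Reactants: 7 7-(benzyloxy)-5-hydroxy-6-iodo-2-(4-methoxyphenyl)chromen-4-one
Product: 8 7-(benzyloxy)-6-iodo-5-methoxy-2-(4-methoxyphenyl)chromen-4-one
Conditions: MeI (5 equiv), K2CO3, DMF, 50 °C
Reagents that add atoms: iodomethane, CI
Why: Williamson O-methylation of the chelated and flanked 5-hydroxyl succeeds with the smallest electrophile, and methyl is chosen here instead of benzyl because it crowds the future alkyne least, is inert to the BF3 of step 9 and is removed at the end by peri-selective BCl3 cleavage.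

Step 7
Reactants: 8 7-(benzyloxy)-6-iodo-5-methoxy-2-(4-methoxyphenyl)chromen-4-one, 9 2-chloro-1,1-dimethoxyethane (chloroacetaldehyde dimethyl acetal)
Product: 12 7-(benzyloxy)-5-methoxy-6-(methoxyethynyl)-2-(4-methoxyphenyl)chromen-4-one, via lithium methoxyacetylide 10 (not isolated), via (methoxyethynyl)zinc chloride 11 (not isolated)
Conditions: 9, LiNEt2 (3.0 equiv), THF, 0 °C; ZnCl2 (1.2 equiv), 0 °C to rt; then 8, Pd(PPh3)4 (5 mol %), THF, rt to 45 °C
Reagents that add atoms: none
Why: Base-induced double elimination from 9 (loss of HCl, then of methanol) and deprotonation give acetylide 10, transmetalation gives 11, and Negishi coupling with iodide 8 forms the aryl–alkynyl bond, the alkynylzinc transmetalating fast enough for a doubly ortho-substituted iodide while ignoring the flavone carbonyl.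

Step 8
Reactants: 12 7-(benzyloxy)-5-methoxy-6-(methoxyethynyl)-2-(4-methoxyphenyl)chromen-4-one, 13 3-ethoxycyclobut-2-en-1-one
Product: 18 7-(benzyloxy)-6-(4-ethoxy-2-hydroxy-6-methoxyphenyl)-5-methoxy-2-(4-methoxyphenyl)chromen-4-one, via (1-ethoxyvinyl)ketene 14 (not isolated), via vinylcyclobutenone adduct 15 (not isolated), via dienylketene 16 (not isolated), via cyclohexadienone tautomer 17 (not isolated)
Conditions: 13 (2.5 equiv, in portions), toluene, 80 °C then 110 °C; then K2CO3, MeOH, rt
Reagents that add atoms: none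
Why: Four-electron electrocyclic ring opening of 13 gives (1-ethoxyvinyl)ketene 14 (ethoxy on the carbon next to the ketene, CH2=C(OEt)–CH=C=O), and its ketene carbon is attacked by the nucleophilic, aryl-bearing carbon of ynol ether 12 in a [2+2] cycloaddition that gives vinylcyclobutenone 15 and creates the two new skeletal bonds C8–C8a and C6–C7 of unit 2. Four-electron opening of 15 gives dienylketene 16, whose six-electron electrocyclisation closes the six-membered carbocycle (ring A of unit 2) by joining the ketene carbon to the terminal methylene, and cyclohexadienone 17 tautomerises to phenol 18. This is the Danheiser benzannulation of a cyclobutenone with an alkoxyalkyne, a known reaction type used here on an aryl-substituted ynol ether. The one selectivity required, aryl ortho and methoxy meta to the new hydroxyl, is secured by the polarisation of the ynol ether, in which oxygen lone-pair donation makes the carbon bearing the flavone the nucleophile while the ketene carbonyl carbon is the only electrophilic site. The methyl ynol ether has no β-hydrogen for retro-ene loss of an alkene on heating, the small O5 methyl keeps the reacting alkyne carbon accessible, and the closing K2CO3/MeOH treatment frees any phenol that excess ketene has esterified. No stereocentre remains (the one in 15 is lost on ring opening) and the new tetra-ortho-substituted biaryl axis forms as a racemate, which is all the target asks for.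

Step 9
Reactants: 18 7-(benzyloxy)-6-(4-ethoxy-2-hydroxy-6-methoxyphenyl)-5-methoxy-2-(4-methoxyphenyl)chromen-4-one
Product: 21 6-(3-acetyl-4-ethoxy-2-hydroxy-6-methoxyphenyl)-7-(benzyloxy)-5-methoxy-2-(4-methoxyphenyl)chromen-4-one, via aryl acetate 19 (not isolated), via difluoroboron chelate 20 (not isolated)
Conditions: Ac2O (3 equiv), BF3·OEt2 (3 equiv), EtOAc, 0 °C to 45 °C; then aq. NaOAc, MeOH, 60 °C
Reagents that add atoms: acetic anhydride, CC(=O)OC(C)=O
Why: O-Acetylation followed by BF3-mediated Fries rearrangement should place the acetyl group on the only free carbon ortho to the hydroxyl (C4a of unit 2), because that isomer is held as the six-membered O,O-difluoroboron chelate 20, which the buffered methanolysis then opens.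

Step 10
Reactants: 21 6-(3-acetyl-4-ethoxy-2-hydroxy-6-methoxyphenyl)-7-(benzyloxy)-5-methoxy-2-(4-methoxyphenyl)chromen-4-one, 22 4-(benzyloxy)benzaldehyde
Product: 23 7-(benzyloxy)-6-{3-[(E)-3-(4-(benzyloxy)phenyl)prop-2-enoyl]-4-ethoxy-2-hydroxy-6-methoxyphenyl}-5-methoxy-2-(4-methoxyphenyl)chromen-4-one
Conditions: KOH (50% aq.), EtOH–THF, rt
Reagents that add atoms: none
Why: Claisen–Schmidt condensation of the new methyl ketone with the non-enolisable aldehyde should give the (E)-chalcone at room temperature, conditions under which the flavone of unit 1 is expected to stay closed.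

Step 11
Reactants: 23 7-(benzyloxy)-6-{3-[(E)-3-(4-(benzyloxy)phenyl)prop-2-enoyl]-4-ethoxy-2-hydroxy-6-methoxyphenyl}-5-methoxy-2-(4-methoxyphenyl)chromen-4-one
Product: 24 7-(benzyloxy)-6-[2-(4-(benzyloxy)phenyl)-5-ethoxy-7-methoxy-4-oxochromen-8-yl]-5-methoxy-2-(4-methoxyphenyl)chromen-4-one
Conditions: I2 (20 mol %), DMSO, 125 °C
Reagents that add atoms: none
Why: Iodine-catalysed oxidative cyclisation of the 2'-hydroxychalcone in DMSO closes ring C of unit 2 through the phenol oxygen set free in the benzannulation, which becomes O1.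

Step 12
Reactants: 24 7-(benzyloxy)-6-[2-(4-(benzyloxy)phenyl)-5-ethoxy-7-methoxy-4-oxochromen-8-yl]-5-methoxy-2-(4-methoxyphenyl)chromen-4-one
Product: 25 5,7-dihydroxy-6-[5-hydroxy-2-(4-hydroxyphenyl)-7-methoxy-4-oxochromen-8-yl]-2-(4-methoxyphenyl)chromen-4-one (CNP0290866.0)
Conditions: BCl3 (12 equiv), C6HMe5 (8 equiv), CH2Cl2, −78 °C to rt; then H2O
Reagents that add atoms: none
Why: Lewis acid ether cleavage in which BCl3, with pentamethylbenzene as benzyl cation trap, removes both benzyl ethers at low temperature and, on warming, the two peri alkyl ethers (O5 methyl of unit 1, O5 ethyl of unit 2) through carbonyl chelation, while the unchelated 4'-OMe of unit 1 and C7–OMe of unit 2 are not expected to be attacked.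

Compound list
1 | 2',4',6'-trihydroxyacetophenone | CC(=O)c1c(O)cc(O)cc1O | starting material
2 | 1-[2,4-bis(benzyloxy)-6-hydroxyphenyl]ethan-1-one | CC(=O)c1c(O)cc(OCc2ccccc2)cc1OCc1ccccc1 | intermediate
3 | 4-methoxybenzaldehyde | COc1ccc(C=O)cc1 | starting material
4 | (E)-1-[2,4-bis(benzyloxy)-6-hydroxyphenyl]-3-(4-methoxyphenyl)prop-2-en-1-one | COc1ccc(/C=C/C(=O)c2c(O)cc(OCc3ccccc3)cc2OCc2ccccc2)cc1 | intermediate
5 | 5,7-bis(benzyloxy)-2-(4-methoxyphenyl)chromen-4-one | COc1ccc(-c2cc(=O)c3c(OCc4ccccc4)cc(OCc4ccccc4)cc3o2)cc1 | intermediate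
6 | 7-(benzyloxy)-5-hydroxy-2-(4-methoxyphenyl)chromen-4-one | COc1ccc(-c2cc(=O)c3c(O)cc(OCc4ccccc4)cc3o2)cc1 | intermediate
7 | 7-(benzyloxy)-5-hydroxy-6-iodo-2-(4-methoxyphenyl)chromen-4-one | COc1ccc(-c2cc(=O)c3c(O)c(I)c(OCc4ccccc4)cc3o2)cc1 | intermediate
8 | 7-(benzyloxy)-6-iodo-5-methoxy-2-(4-methoxyphenyl)chromen-4-one | COc1ccc(-c2cc(=O)c3c(OC)c(I)c(OCc4ccccc4)cc3o2)cc1 | intermediate
9 | 2-chloro-1,1-dimethoxyethane (chloroacetaldehyde dimethyl acetal) | COC(CCl)OC | starting material
10 | lithium methoxyacetylide | [Li]C#COC | intermediate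
11 | (methoxyethynyl)zinc chloride | COC#C[Zn]Cl | intermediate
12 | 7-(benzyloxy)-5-methoxy-6-(methoxyethynyl)-2-(4-methoxyphenyl)chromen-4-one | COC#Cc1c(OCc2ccccc2)cc2oc(-c3ccc(OC)cc3)cc(=O)c2c1OC | intermediate
13 | 3-ethoxycyclobut-2-en-1-one | CCOC1=CC(=O)C1 | starting material
14 | (1-ethoxyvinyl)ketene (3-ethoxybuta-1,3-dien-1-one) | C=C(OCC)C=C=O | intermediate
15 | 7-(benzyloxy)-6-[3-(1-ethoxyethenyl)-2-methoxy-4-oxocyclobut-1-en-1-yl]-5-methoxy-2-(4-methoxyphenyl)chromen-4-one (racemic) | CCOC(=C)C1C(=O)C(c2c(OCc3ccccc3)cc3oc(-c4ccc(OC)cc4)cc(=O)c3c2OC)=C1OC | intermediate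
16 | (3E)-2-[7-(benzyloxy)-5-methoxy-2-(4-methoxyphenyl)-4-oxochromen-6-yl]-5-ethoxy-3-methoxyhexa-1,3,5-trien-1-one | C=C(OCC)/C=C(OC)\C(=C=O)c1c(OCc2ccccc2)cc2oc(-c3ccc(OC)cc3)cc(=O)c2c1OC | intermediate
17 | 7-(benzyloxy)-6-(4-ethoxy-2-methoxy-6-oxocyclohexa-1,3-dien-1-yl)-5-methoxy-2-(4-methoxyphenyl)chromen-4-one | CCOC1=CC(OC)=C(c2c(OCc3ccccc3)cc3oc(-c4ccc(OC)cc4)cc(=O)c3c2OC)C(=O)C1 | intermediate
18 | 7-(benzyloxy)-6-(4-ethoxy-2-hydroxy-6-methoxyphenyl)-5-methoxy-2-(4-methoxyphenyl)chromen-4-one (racemic axis) | CCOc1cc(O)c(-c2c(OCc3ccccc3)cc3oc(-c4ccc(OC)cc4)cc(=O)c3c2OC)c(OC)c1 | intermediate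
19 | 2-[7-(benzyloxy)-5-methoxy-2-(4-methoxyphenyl)-4-oxochromen-6-yl]-5-ethoxy-3-methoxyphenyl acetate | CCOc1cc(OC(C)=O)c(-c2c(OCc3ccccc3)cc3oc(-c4ccc(OC)cc4)cc(=O)c3c2OC)c(OC)c1 | intermediate
20 | O,O-difluoroboron chelate of 21 | CCOc1cc(OC)c(-c3c(OCc4ccccc4)cc4oc(-c5ccc(OC)cc5)cc(=O)c4c3OC)c2c1C(C)=[O+][B-](F)(F)O2 | intermediate
21 | 6-(3-acetyl-4-ethoxy-2-hydroxy-6-methoxyphenyl)-7-(benzyloxy)-5-methoxy-2-(4-methoxyphenyl)chromen-4-one | CCOc1cc(OC)c(-c2c(OCc3ccccc3)cc3oc(-c4ccc(OC)cc4)cc(=O)c3c2OC)c(O)c1C(C)=O | intermediate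
22 | 4-(benzyloxy)benzaldehyde | O=Cc1ccc(OCc2ccccc2)cc1 | starting material
23 | 7-(benzyloxy)-6-{3-[(E)-3-(4-(benzyloxy)phenyl)prop-2-enoyl]-4-ethoxy-2-hydroxy-6-methoxyphenyl}-5-methoxy-2-(4-methoxyphenyl)chromen-4-one | CCOc1cc(OC)c(-c2c(OCc3ccccc3)cc3oc(-c4ccc(OC)cc4)cc(=O)c3c2OC)c(O)c1C(=O)/C=C/c1ccc(OCc2ccccc2)cc1 | intermediate
24 | 7-(benzyloxy)-6-[2-(4-(benzyloxy)phenyl)-5-ethoxy-7-methoxy-4-oxochromen-8-yl]-5-methoxy-2-(4-methoxyphenyl)chromen-4-one | CCOc1cc(OC)c(-c2c(OCc3ccccc3)cc3oc(-c4ccc(OC)cc4)cc(=O)c3c2OC)c2oc(-c3ccc(OCc4ccccc4)cc3)cc(=O)c12 | intermediate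
25 | 5,7-dihydroxy-6-[5-hydroxy-2-(4-hydroxyphenyl)-7-methoxy-4-oxochromen-8-yl]-2-(4-methoxyphenyl)chromen-4-one (CNP0290866.0) | COc1ccc(-c2cc(=O)c3c(O)c(-c4c(OC)cc(O)c5c(=O)cc(-c6ccc(O)cc6)oc45)c(O)cc3o2)cc1 | target

Total step count: 12.
Longest linear sequence: 12 steps (1 to 25); compounds 3, 9, 13 and 22 enter as purchased building blocks.

Steps most likely to fail

Step 8. The donor-substituted cyclobutenone may open too slowly and the ketene be lost to self-condensation. The ketene may also fail to reach the alkyne carbon that sits between two ortho substituents, or the ynol ether may be hydrated or degraded on prolonged heating. The fallback makes the biaryl bond by cross-coupling and brings ring A of unit 2 in intact; it sets out from iodide 8 and comes back to the route at 21. Phloroglucinol F1 would be converted with MOMCl and i-Pr2NEt into 3,5-bis(methoxymethoxy)phenol F2 and ethylated (EtI, K2CO3, DMF) to 1-ethoxy-3,5-bis(methoxymethoxy)benzene F3. Lithiation between the two MOM ethers (n-BuLi, THF, 0 °C) and borylation (B(OMe)3, then aq. NH4Cl) would give [4-ethoxy-2,6-bis(methoxymethoxy)phenyl]boronic acid F4. Suzuki–Miyaura coupling of F4 with 8 (Pd(OAc)2, SPhos, K3PO4, toluene–H2O, 100 °C) should give 7-(benzyloxy)-6-[4-ethoxy-2,6-bis(methoxymethoxy)phenyl]-5-methoxy-2-(4-methoxyphenyl)chromen-4-one F5, and HCl in MeOH should free the symmetric resorcinol 7-(benzyloxy)-6-(4-ethoxy-2,6-dihydroxyphenyl)-5-methoxy-2-(4-methoxyphenyl)chromen-4-one F6. C-Acetylation as in step 9, followed by mild methanolysis of any O-acetate, should give 6-(3-acetyl-4-ethoxy-2,6-dihydroxyphenyl)-7-(benzyloxy)-5-methoxy-2-(4-methoxyphenyl)chromen-4-one F7; the two open ring carbons are equivalent, so no regiochemical question arises. MeI (1 equiv) with K2CO3 in acetone should then methylate only the hydroxyl that is not hydrogen-bonded to the acetyl group, giving 21.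

Step 9. Acylation may go to the ring carbon para to the hydroxyl (between OMe and OEt) instead of ortho, and the Lewis acid may strip the O7 benzyl group of unit 1. That oxygen is free in the target, so the loss is not fatal, but it divides the material. The fallback brings the carbon in under non-acidic, strictly ortho-directing conditions; it sets out from 18 and comes back at 21. Formylation through the magnesium phenoxide (MgCl2, Et3N, (CH2O)n, MeCN, reflux) should give 7-(benzyloxy)-6-(4-ethoxy-3-formyl-2-hydroxy-6-methoxyphenyl)-5-methoxy-2-(4-methoxyphenyl)chromen-4-one F8. Aldehyde-selective methyl addition (MeTi(Oi-Pr)3, 2.5 equiv, THF, −20 °C to rt) should give racemic 7-(benzyloxy)-6-[4-ethoxy-2-hydroxy-3-(1-hydroxyethyl)-6-methoxyphenyl]-5-methoxy-2-(4-methoxyphenyl)chromen-4-one F9, and benzylic oxidation (MnO2, CH2Cl2, rt) should give 21.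

Step 7. Coupling at the doubly ortho-substituted iodide may be slow, so that the basic acetylide solution decomposes or its residual amide attacks the flavone first; the ynol ether may also be hydrated during isolation. The fallback separates reagent making from coupling and uses a neutral, purified carbon nucleophile; it sets out from 8 and 9 and comes back at 12. Acetylide 10, made from 9 as in step 7, would be quenched with Bu3SnCl to give distillable tributyl(methoxyethynyl)stannane F10. Stille coupling of F10 with 8 (PdCl2(PPh3)2, Et4NCl, DMF, 60 °C), with chromatography on base-washed silica, should give 12.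

Further compounds
F1 | step 8 | phloroglucinol | Oc1cc(O)cc(O)c1
F2 | step 8 | 3,5-bis(methoxymethoxy)phenol | COCOc1cc(O)cc(OCOC)c1
F3 | step 8 | 1-ethoxy-3,5-bis(methoxymethoxy)benzene | CCOc1cc(OCOC)cc(OCOC)c1
F4 | step 8 | [4-ethoxy-2,6-bis(methoxymethoxy)phenyl]boronic acid | CCOc1cc(OCOC)c(B(O)O)c(OCOC)c1
F5 | step 8 | 7-(benzyloxy)-6-[4-ethoxy-2,6-bis(methoxymethoxy)phenyl]-5-methoxy-2-(4-methoxyphenyl)chromen-4-one | CCOc1cc(OCOC)c(-c2c(OCc3ccccc3)cc3oc(-c4ccc(OC)cc4)cc(=O)c3c2OC)c(OCOC)c1
F6 | step 8 | 7-(benzyloxy)-6-(4-ethoxy-2,6-dihydroxyphenyl)-5-methoxy-2-(4-methoxyphenyl)chromen-4-one | CCOc1cc(O)c(-c2c(OCc3ccccc3)cc3oc(-c4ccc(OC)cc4)cc(=O)c3c2OC)c(O)c1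
F7 | step 8 | 6-(3-acetyl-4-ethoxy-2,6-dihydroxyphenyl)-7-(benzyloxy)-5-methoxy-2-(4-methoxyphenyl)chromen-4-one | CCOc1cc(O)c(-c2c(OCc3ccccc3)cc3oc(-c4ccc(OC)cc4)cc(=O)c3c2OC)c(O)c1C(C)=O
F8 | step 9 | 7-(benzyloxy)-6-(4-ethoxy-3-formyl-2-hydroxy-6-methoxyphenyl)-5-methoxy-2-(4-methoxyphenyl)chromen-4-one | CCOc1cc(OC)c(-c2c(OCc3ccccc3)cc3oc(-c4ccc(OC)cc4)cc(=O)c3c2OC)c(O)c1C=O
F9 | step 9 | 7-(benzyloxy)-6-[4-ethoxy-2-hydroxy-3-(1-hydroxyethyl)-6-methoxyphenyl]-5-methoxy-2-(4-methoxyphenyl)chromen-4-one (racemic) | CCOc1cc(OC)c(-c2c(OCc3ccccc3)cc3oc(-c4ccc(OC)cc4)cc(=O)c3c2OC)c(O)c1C(C)O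
F10 | step 7 | tributyl(methoxyethynyl)stannane | CCCC[Sn](CCCC)(CCCC)C#COC
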